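**Retrosynthetic overview**
1. Target 17 comes from the 7-O-acetyl coumarin 16 by deacetylation.
2. The coumarin C3–C4 bond of 16 is made by a Perkin–Oglialoro (aldol-type) condensation joining arylacetic acid 10 (its CH2 becomes C3) and salicylaldehyde 13 (its CHO becomes C4). The pyranone ring closes in the same step and is the last ring formed.
3. Acid 10 comes from chromene aldehyde 5 by one-carbon homologation (TosMIC), nitrile hydrolysis and hydrogenation. Aldehyde 5 comes from 2,4-dihydroxybenzaldehyde 1 and prenal 2 by chromenylation (dimethylpyran ring formed first) and O-methylation.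
4. Aldehyde 13 comes from 5-methoxyresorcinol 11 by Vilsmeier–Haack formylation.

Assumption: the target SMILES has no stereocentre (the molecule is achiral), so no enantiocontrol is needed and the route only has to deliver the correct constitution.

**Step 1**
Reactants: 1 2,4-dihydroxybenzaldehyde; 2 3-methylbut-2-enal (prenal)
Product: 4 5-hydroxy-2,2-dimethyl-2H-chromene-6-carbaldehyde, via ortho-quinone methide 3 (not isolated)
Conditions: ethylenediammonium diacetate (10 mol %), xylene, reflux, 8 h
Reagents that add atoms: none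
Why: Amine-catalysed Knoevenagel-type C-alkylation at C3 of the resorcinol (between the two oxygens), loss of water to quinone methide 3 and oxa-6π electrocyclisation onto the non-chelated 4-oxygen give the angular 2H-chromene (formal [3+3] chromenylation); no stereocentre is formed.

**Step 2**
Reactants: 4 5-hydroxy-2,2-dimethyl-2H-chromene-6-carbaldehyde
Product: 5 5-methoxy-2,2-dimethyl-2H-chromene-6-carbaldehyde
Conditions: MeI, K2CO3, DMF, 40 °C
Reagents that add atoms: iodomethane, CI
Why: Williamson O-methylation (SN2) of the only phenol, whose hydrogen bond to the aldehyde is broken by carbonate in DMF; aldehyde and chromene are inert.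

**Step 3**
Reactants: 5 5-methoxy-2,2-dimethyl-2H-chromene-6-carbaldehyde
Product: 7 2-(5-methoxy-2,2-dimethyl-2H-chromen-6-yl)acetonitrile, via N-(1-tosylalkenyl)formamide 6 (not isolated)
Conditions: TosMIC, KOtBu, DME, −40 °C; then MeOH, reflux
Reagents that add atoms: p-toluenesulfonylmethyl isocyanide (TosMIC), Cc1ccc(cc1)S(=O)(=O)C[N+]#[C-]
Why: Van Leusen reductive cyanation: the TosMIC anion adds to the aldehyde, the oxazoline opens to formamide 6, and methanolysis of the formyl group followed by loss of sulfinate gives the homologous nitrile; the chromene and aryl ether do not react with base.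

**Step 4**
Reactants: 7 2-(5-methoxy-2,2-dimethyl-2H-chromen-6-yl)acetonitrile
Product: 9 2-(5-methoxy-2,2-dimethyl-2H-chromen-6-yl)acetic acid, via primary amide 8 (not isolated)
Conditions: KOH, EtOH/H2O, reflux; then aq. HCl, 0 °C, pH 3
Reagents that add atoms: water, O; potassium hydroxide, [K+].[OH-]
Why: Base-mediated nitrile hydrolysis through the amide to the carboxylate, freed by brief cold acidification that the 2,2-dimethylchromene tolerates.

**Step 5**
Reactants: 9 2-(5-methoxy-2,2-dimethyl-2H-chromen-6-yl)acetic acid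
Product: 10 2-(5-methoxy-2,2-dimethylchroman-6-yl)acetic acid
Conditions: H2 (1 atm), 10% Pd/C, EtOAc, rt
Reagents that add atoms: none
Why: Heterogeneous catalytic hydrogenation of the cis-disubstituted styrenyl C3=C4 bond, the only reducible group present now that the aldehyde has been converted.

**Step 6**
Reactants: 11 5-methoxybenzene-1,3-diol (5-methoxyresorcinol)
Product: 13 2,4-dihydroxy-6-methoxybenzaldehyde, via aryl iminium chloride 12 (not isolated)
Conditions: POCl3, DMF, MeCN, 0 °C to rt; then H2O, 50 °C
Reagents that add atoms: N,N-dimethylformamide, CN(C)C=O; water, O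
Why: Vilsmeier–Haack formylation (electrophilic aromatic substitution) goes mainly to C4, para to one OH and ortho to the other and twice as abundant as C2; the minor symmetrical 2,6-dihydroxy-4-methoxy isomer is removed by chromatography or crystallisation.

**Step 7**
Reactants: 10 2-(5-methoxy-2,2-dimethylchroman-6-yl)acetic acid; 13 2,4-dihydroxy-6-methoxybenzaldehyde
Product: 16 5-methoxy-3-(5-methoxy-2,2-dimethylchroman-6-yl)-2-oxo-2H-chromen-7-yl acetate, via mixed anhydride 14 (not isolated), via aldehyde diacetate 15 (not isolated)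
Conditions: Ac2O, Et3N, 115 °C, 12 h
Reagents that add atoms: acetic anhydride, CC(=O)OC(C)=O
Why: Perkin–Oglialoro condensation: the enolate of mixed anhydride 14 adds aldol-fashion to the aldehyde of 15, and β-elimination with acyl transfer and lactonisation onto the ortho oxygen gives the 3-arylcoumarin, the 7-OH staying protected as its acetate; no stereocentre is formed.

**Step 8**
Reactants: 16 5-methoxy-3-(5-methoxy-2,2-dimethylchroman-6-yl)-2-oxo-2H-chromen-7-yl acetate
Product: 17 7-hydroxy-5-methoxy-3-(5-methoxy-2,2-dimethylchroman-6-yl)-2H-chromen-2-one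
Conditions: TsOH·H2O (10 mol %), MeOH, 55 °C
Reagents that add atoms: none
Why: Acid-catalysed transesterification (methanolysis) of the aryl acetate; the coumarin lactone, both aryl methyl ethers and the chroman ether are stable under these conditions.

**Compound list**
1 | 2,4-dihydroxybenzaldehyde | O=Cc1ccc(O)cc1O | starting material
2 | 3-methylbut-2-enal (prenal) | CC(C)=CC=O | starting material
3 | ortho-quinone methide: 4-formyl-3-hydroxy-2-(3-methylbut-2-en-1-ylidene)cyclohexa-3,5-dien-1-one | O=CC1=C(O)C(=CC=C(C)C)C(=O)C=C1 | intermediate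
4 | 5-hydroxy-2,2-dimethyl-2H-chromene-6-carbaldehyde | O=Cc1ccc2c(C=CC(C)(C)O2)c1O | intermediate
5 | 5-methoxy-2,2-dimethyl-2H-chromene-6-carbaldehyde | O=Cc1ccc2c(C=CC(C)(C)O2)c1OC | intermediate
6 | N-[2-(5-methoxy-2,2-dimethyl-2H-chromen-6-yl)-1-(4-methylphenylsulfonyl)ethenyl]formamide (alkene geometry not defined) | O=CNC(=Cc1ccc2c(C=CC(C)(C)O2)c1OC)S(=O)(=O)c1ccc(C)cc1 | intermediate
7 | 2-(5-methoxy-2,2-dimethyl-2H-chromen-6-yl)acetonitrile | N#CCc1ccc2c(C=CC(C)(C)O2)c1OC | intermediate
8 | 2-(5-methoxy-2,2-dimethyl-2H-chromen-6-yl)acetamide | NC(=O)Cc1ccc2c(C=CC(C)(C)O2)c1OC | intermediate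
9 | 2-(5-methoxy-2,2-dimethyl-2H-chromen-6-yl)acetic acid | OC(=O)Cc1ccc2c(C=CC(C)(C)O2)c1OC | intermediate
10 | 2-(5-methoxy-2,2-dimethylchroman-6-yl)acetic acid | OC(=O)Cc1ccc2c(CCC(C)(C)O2)c1OC | intermediate
11 | 5-methoxybenzene-1,3-diol (5-methoxyresorcinol) | COc1cc(O)cc(O)c1 | starting material
12 | N-[(2,4-dihydroxy-6-methoxyphenyl)methylidene]-N-methylmethanaminium chloride | C[N+](C)=Cc1c(O)cc(O)cc1OC.[Cl-] | intermediate
13 | 2,4-dihydroxy-6-methoxybenzaldehyde | COc1cc(O)cc(O)c1C=O | intermediate
14 | acetic 2-(5-methoxy-2,2-dimethylchroman-6-yl)acetic anhydride | CC(=O)OC(=O)Cc1ccc2c(CCC(C)(C)O2)c1OC | intermediate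
15 | 4-formyl-5-methoxy-1,3-phenylene diacetate | COc1cc(OC(C)=O)cc(OC(C)=O)c1C=O | intermediate
16 | 5-methoxy-3-(5-methoxy-2,2-dimethylchroman-6-yl)-2-oxo-2H-chromen-7-yl acetate | COc1c(-c2cc3c(OC)cc(OC(C)=O)cc3oc2=O)ccc2c1CCC(C)(C)O2 | intermediate
17 | 7-hydroxy-5-methoxy-3-(5-methoxy-2,2-dimethylchroman-6-yl)-2H-chromen-2-one | COc1c(-c2cc3c(OC)cc(O)cc3oc2=O)ccc2c1CCC(C)(C)O2 | target

**Totals**
Total step count: 8. Longest linear sequence: 7 steps (steps 1, 2, 3, 4, 5, 7, 8).

**Steps most likely to fail and their fallbacks**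

Step 7 (Perkin–Oglialoro condensation) is the most exposed: both partners are electron-rich and ortho-substituted, so conversion can be low and decarboxylated stilbene can form. The fallback sets out from acid 10 (together with aldehyde 13) and comes back at target 17, so step 8 is not needed. Acid 10 is esterified (MeOH, H2SO4 cat., reflux) to methyl 2-(5-methoxy-2,2-dimethylchroman-6-yl)acetate F1. Aldehyde 13 is protected on both phenols (MOMCl, NaH, DMF, 0 °C to rt) as 2-methoxy-4,6-bis(methoxymethoxy)benzaldehyde F2. The lithium enolate of F1 (LiN(iPr)2, THF, −78 °C) is added to F2 in a directed aldol addition to give methyl 3-hydroxy-3-[2-methoxy-4,6-bis(methoxymethoxy)phenyl]-2-(5-methoxy-2,2-dimethylchroman-6-yl)propanoate F3, a racemic diastereomer mixture whose two centres are destroyed in the next operation. Warming F3 with HCl in MeOH at 60 °C removes both MOM groups, lactonises the freed ortho phenol onto the ester and dehydrates the benzylic alcohol, giving 17 directly.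

Step 3 (TosMIC reductive cyanation) can stall at oxazoline-type by-products with an electron-rich ortho-methoxy aldehyde. The fallback sets out from aldehyde 5 and comes back at acid 9, so step 4 is bypassed. Wittig methoxymethylenation with Ph3P=CHOMe (from (methoxymethyl)triphenylphosphonium chloride and KOtBu, THF, 0 °C) gives 5-methoxy-6-(2-methoxyethenyl)-2,2-dimethyl-2H-chromene F4 as an E/Z mixture. Mild hydrolysis (aq. HCO2H, THF, rt) gives 2-(5-methoxy-2,2-dimethyl-2H-chromen-6-yl)acetaldehyde F5, used crude. Pinnick oxidation (NaClO2, NaH2PO4, 2-methylbut-2-ene, tBuOH/H2O, 0 °C) then delivers 9.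

Step 1 (chromenylation with prenal) can give moderate yields through enal oligomerisation or some linear isomer. The fallback sets out from 1 and comes back at 4. The non-chelated 4-OH of 1 is alkylated with 3-chloro-3-methylbut-1-yne (K2CO3, KI, acetone, reflux) to give 2-hydroxy-4-[(2-methylbut-3-yn-2-yl)oxy]benzaldehyde F6. Heating F6 in N,N-diethylaniline at 190 °C triggers an aryl propargyl Claisen rearrangement, enolisation, 1,5-hydrogen shift and oxa-6π electrocyclisation, which closes regioselectively at C3 to give 4.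

**Further compounds**
F1 | step 7 | methyl 2-(5-methoxy-2,2-dimethylchroman-6-yl)acetate | COC(=O)Cc1ccc2c(CCC(C)(C)O2)c1OC
F2 | step 7 | 2-methoxy-4,6-bis(methoxymethoxy)benzaldehyde | COCOc1cc(OC)c(C=O)c(OCOC)c1
F3 | step 7 | methyl 3-hydroxy-3-[2-methoxy-4,6-bis(methoxymethoxy)phenyl]-2-(5-methoxy-2,2-dimethylchroman-6-yl)propanoate (racemic diastereomer mixture) | COC(=O)C(c1ccc2c(CCC(C)(C)O2)c1OC)C(O)c1c(OC)cc(OCOC)cc1OCOC
F4 | step 3 | 5-methoxy-6-(2-methoxyethenyl)-2,2-dimethyl-2H-chromene (E/Z mixture) | COC=Cc1ccc2c(C=CC(C)(C)O2)c1OC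
F5 | step 3 | 2-(5-methoxy-2,2-dimethyl-2H-chromen-6-yl)acetaldehyde | O=CCc1ccc2c(C=CC(C)(C)O2)c1OC
F6 | step 1 | 2-hydroxy-4-[(2-methylbut-3-yn-2-yl)oxy]benzaldehyde | C#CC(C)(C)Oc1ccc(C=O)c(O)c1
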